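| flask | substrate | partner | target | time |
|---|---|---|---|---|
| elm | 0.600 M | 0.900 M |  |  |
| ash | 0.300 M | 0.600 M |  |  |
| cedar | 0.300 M | 0.900 M |  |  |
| oak | 0.600 M | 0.900 M | 0.480 M | 18 min |

| run | time / min | [target] / M |
|---|---|---|
| elm run | 1.4 | 0.0207 |
| elm run | 4.2 | 0.0541 |
| elm run | 7.9 | 0.0875 |
| elm run | 13 | 0.1106 |
| elm run | 18 | 0.1264 |
| ash run | 1.4 | 0.0069 |
| ash run | 4.2 | 0.0234 |
| ash run | 7.9 | 0.0384 |
| ash run | 13 | 0.0501 |
| ash run | 18 | 0.0570 |
| cedar run | 1.4 | 0.0052 |
| cedar run | 4.2 | 0.0260 |
| cedar run | 7.9 | 0.0445 |
| cedar run | 13 | 0.0598 |
| cedar run | 18 | 0.0650 |

(standard deviation of a reading: 0.002 M)

* reaction order in [substrate] at the outset, round the charge of the elm run, defined at two percent of the substrate turned into target (one fixed amount of target, the same in the runs compared)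
* reaction order in [partner] at the outset, round the charge of the elm run, defined at two percent of the substrate turned into target
* target in the oak run at 18 min, as a share of the substrate charged

- Overall: substrate + partner -> target.
- Constant volume, constant temperature.
- The analysis sees a species whether free or bound.
- "The second partner" is partner.
- An order is taken over about fifteen percent of the charge, up and down.
- A share of target counts the target that was charged too.

Late in the elm run target still rose, but at 0.00316 M/min between the last two readings, slower than the 0.0148 M/min of the first reading, with 21.1% of the substrate showing as target. I read the gap as target leaving in proportion to what stands.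

Elm over cedar at 18 min was 1.94 for twice the substrate, so I let production follow the substrate left, the limiting reagent. Cedar over ash was 1.14 for 1.50 times the partner, so I passed over the fall in partner. The first reading carries a scatter of 0.00143 M/min in that early rate.

The last two readings of the elm run averaged 0.119 M, which I took as the target midway through that stretch. Counting that target as substrate used:

production there: 0.0119 M/min

first leak constant: 0.0735 /min

The oak run has the substrate and partner of the elm run, so I took its charged target as the large thing, decaying, and the elm reading as the correction, supposing that charged target leaves production untouched:

oak target at the asked time, elm reading plus surviving charge: 0.254 M, or 42.4% of the substrate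

The weak link was the substrate left, which counted target seen and not target already lost. A triangle under the elm curve gave that loss:

target lost by then: 0.0675 M

production there, reforged: 0.0102 M/min

leak constant, the share of standing target lost per minute: 0.0594 /min

oak target: 0.291 M, or 48.5% of the substrate

The forecast put the oak run at 98%, between 78% and 104%, “with some allowance for a reverse reaction or inhibition”, and the orders at 1.05 in substrate and 0.37 in partner.

The flask gave 47.9% for the oak run, with orders of 1.0 in substrate and 0.52 in partner.

    substrate + partner ⇌ intermediate, settled at all times (1.350 /M)
    intermediate → target (0.1560 /min)
    target → decomposed product (0.05994 /min)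
    2 partner ⇌ idle reagent dimer, settled at all times (15.00 /M)

The path from target to decomposed product drains the oak run: with it taken away, the oak run ends at 116% instead of 47.9%, a difference of 68 percentage points. At my leak constant, the charged target loses about 52.6% of the substrate charged. The remaining 15 points or so are target made in the oak run and lost within it.

The earlier runs and the new flask are calculated from invented constants.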